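## The problem

Compound 27 is a bis-lactone. Ring A is a 3-alkyl-5,6-dihydro-2H-pyran-2-one (O1, C2 carbonyl, C3=C4, C5, C6). It is joined through the single bond C6–C3′ to ring B, a γ-butyrolactone (C1′ carbonyl, C2′, C3′, C4′–O). C3 carries an (E)-4-methylhex-3-enyl chain that ends in a 2,6,6-trimethylcyclohexene.

The only stereocentres, C6 (R) and C3′ (R), are vicinal but lie on different rings. In the target neither ring can pass its configuration to the other, so they must be set independently or tied for a time into one ring.

Three groups limit the reagents. The 1,5-diene of the chain is sensitive to strong acid (cation–olefin cyclisation) and to hydrogenation. The conjugated δ-lactone is sensitive to base (γ-deprotonation with ring opening, conjugate addition). The C3=C4 bond must be cis for ring A to close, which in an open precursor means a Z-trisubstituted enoate.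

The enabling feature is that C1′ lies γ to two oxygens, the one on C6 and the one on C4′. If C4′ is raised to a carboxyl, C6 and C3′ become the ketone carbon and the α-carbon of a 2-acylsuccinate, and the C6 oxygen can lactonise onto C1′. In that temporary five-membered ring the C5 arm and the C4′ carboxyl are vicinal ring substituents, and their trans arrangement corresponds to (6R,3′R) in 27. C6 can therefore be set by a catalyst and C3′ by equilibration. Ring A can only be closed by the C6 oxygen, so releasing that oxygen at the end sends the C1′ carboxyl to the C4′ oxygen, which is ring B.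

## Retrosynthesis

**Ring A and the position of the γ-lactone (27 ⇒ 26 ⇒ 25 ⇒ 24).** The O1–C2 bond of ring A is cut to the Z-hydroxy enoate 26, and the O(C4′)–C1′ bond of ring B is exchanged for an O(C6)–C1′ bond, giving 25 and its silyl ether 24. Keeping ring B intact through the route would require the C6 and C4′ hydroxyls to be told apart by protecting groups early. Here the temporary lactone does that for free. The precursor 24 has no ring A and one free carboxyl derivative. The forward step must remove a primary silyl ether, move a γ-lactone from a secondary to a primary oxygen and close a δ-lactone, all under acid mild enough for the 1,5-diene.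

**The C3=C4 bond (24 ⇒ 23 + 10).** Cutting the enoate double bond by a Horner–Wadsworth–Emmons disconnection separates the chiral C4–C6/C1′–C4′ part, aldehyde 23, from the achiral terpenoid chain, phosphonate 10. The neighbouring cuts (C3–chain by cross-coupling, or C2–C3) would need ring A first and a halogenated bis-lactone. The olefination cut is the most convergent, and the diene arrives after every hydrogenation step. The forward reaction must be Z-selective with an α-branched reagent and must not eliminate the β-acyloxy group of 23.

**The chain phosphonate (10 ⇒ 8 + 9; 8 ⇒ 7 ⇒ 3 + 4; 3 ⇒ 1).** The bond from the phosphonate α-carbon to the chain is cut to iodide 8 and the diaryl phosphonoacetate 9. The E-trisubstituted alkene of 8 is traced through alcohol 7 to alkyne 3 and oxirane 4 by a syn-methylmetalation, and 3 to dihydro-β-ionone 1. Olefination or cyclopropylcarbinyl rearrangement of the methyl ketone 1 would keep its methyl group but give E/Z mixtures. The alkyne route fixes the geometry by mechanism. Each precursor is simpler by one C–C bond; the forward steps need only regioselective enolisation of 1 and a clean alkenyl transfer to 4.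

**Oxidation levels at C4 and C4′ (23 ⇒ 22 ⇒ 21 ⇒ 20 ⇒ 19 ⇒ 18).** No skeletal bond is cut. The aldehyde is traced to a benzyl ether (22, 21), and the silyloxymethyl group to a carboxylic acid (20, 19) and its tert-butyl ester 18. A tert-butyl ester and a benzyl ether are cleaved independently of each other and of the lactone, and borane reduces the acid in the presence of the lactone. The forward steps must avoid base while the C4′ hydroxyl is free.

**The key disconnection (18 ⇒ 17 ⇒ 16 ⇒ 15).** The lactone C–O bond between the C6 oxygen and C1′ and the C6–H bond are cut, giving the hydroxy diester 16 and then the racemic 2-acylsuccinate 15. Both stereocentres disappear: C6 becomes a ketone and C3′ an enolisable carbon. An aldol or allylation cut of C6–C3′ would have to set two acyclic vicinal centres kinetically. This cut needs one catalyst for C6 and equilibration (through 17) for C3′. The forward step must reduce one ketone face irrespective of the C3′ configuration and lactonise onto the methyl ester only.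

**The acylsuccinate (15 ⇒ 13 + 14; 13 ⇒ 11 + 12).** The C2′–C3′ bond is cut by enolate alkylation to β-keto ester 13 and methyl bromoacetate 14. The C4–C5 bond is cut by γ-alkylation of the dianion of tert-butyl acetoacetate 11 with benzyl chloromethyl ether 12. The alternative of acylating a malonate with a 3-benzyloxypropanoyl unit costs one step more. All four components are commercial; the forward steps are standard enolate alkylations.

## Roads not taken

**Alternative 1:** Ring A is cut at C5–C6 and O1–C2. Forward, the chain-bearing methoxydiene A2 and the ring B aldehyde A3 would combine in an oxa-Diels–Alder reaction under a chiral tridentate Schiff-base complex, (salicylaldimine)CrCl (trivalent chromium). The product is the cis lactol methyl ether A1, which is then oxidised at C2 to 27.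
- Merits: this is the most convergent plan. Ring A, C6 and the chain are placed in one catalytic step, and the C3=C4 geometry is cis by construction, so no Z-olefination is needed. On both counts it is better than the chosen route.
- Weak points: C3′ is not made by the key step. A3 needs its own asymmetric synthesis and is an α-stereogenic, β-acyloxy aldehyde that can epimerise or eliminate under Lewis acid. The catalyst must also work with or against the bias of A3. A2 is an acid-sensitive 2-alkyl-1-methoxydiene of defined enol ether geometry, itself several steps. The acetal carbon of A1 must be oxidised next to the 1,5-diene.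
- Comparison: the chosen plan has a longer linear sequence. Against that it makes both stereocentres in one operation from achiral material, and the labile centre C3′ is corrected thermodynamically rather than carried through in a fragile aldehyde.

**Alternative 2:** Ring B is cut at C2′–C3′. Forward, the diazoacetate A5 of the ring A hydroxyethyl compound would be decomposed by Rh2(MPPIM)4 (divalent rhodium), and the carbenoid would insert into one C3′–H bond to give the chain-free bis-lactone A4.
- Merits: ring B and C3′ arise from an unfunctionalised methylene without protecting groups. No lactone transposition is needed, and A4 would serve for analogues with other chains. In the number of operations on the bis-lactone core it is at least equal to the chosen route.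
- Weak points: the two C3′ hydrogens are diastereotopic next to C6, so catalyst and substrate control may be mismatched. Insertion into the oxygen-activated C6–H bond and carbene dimerisation compete. C6 needs a separate asymmetric step before A5. The chain must be attached to C3 of A4 by halogenation and cross-coupling on a base-sensitive compound.
- Comparison: the chosen plan needs one asymmetric catalyst, not two, and attaches the chain by the same olefination that prepares ring A.

**Alternative 3:** Ring B is cut at C1′–C2′. Forward, the 1,1-disubstituted allylic alcohol A7, which already holds ring A and the chain, would be hydroformylated with Rh(acac)(CO)2 and a chiral bisphosphorus ligand. The aldehyde formed at the terminal carbon closes onto the C4′ hydroxyl to give lactol A6, and one oxidation gives 27.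
- Merits: it is the most atom-economic endgame. Ring B comes from CO and H2 on the finished skeleton, without protecting groups and without a transposition, and the finish is shorter than the chosen one.
- Weak points: enantioselective hydroformylation of 1,1-disubstituted alkenes with a new β-stereocentre is among the less developed cases, and here the adjacent C6 adds its own 1,2-induction. There is no way to correct C3′ afterwards. The rhodium hydride meets three further alkenes, of which the enoate may be reduced and the chain alkene isomerised. A7 still needs C6 set separately.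
- Comparison: the chosen plan is longer, but both centres are controlled by well-understood elements (catalyst at C6, ring thermodynamics at C3′), and hydrogen never meets the diene.

Key step: step 7

Assumptions (remarks on the chemistry):
- The 6R outcome with the (R)-ligand follows the empirical rule for 3-oxo esters, in which the α-carbon branch outranks the alkyl branch, as it does here. Should the sense prove opposite, the (S)-ligand is used and nothing else changes.
- Reagent 9 is taken as purchased.
- Metal enolates, acetylides and phosphonate anions that are only the deprotonated form of a numbered compound are not numbered separately.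

## Route

Step 1
Reactants: 1 dihydro-β-ionone
Product: 3 2-(but-3-yn-1-yl)-1,3,3-trimethylcyclohex-1-ene, via enol phosphate 2 (not isolated)
Conditions: LiN(i-Pr)2 (1.05 equiv), THF, −78 °C; ClP(O)(OEt)2, −78 °C → rt; then LiN(i-Pr)2 (2.3 equiv), THF, −78 °C → rt; H2O
Reagents that add atoms: none
Why: One-flask conversion of a methyl ketone into a terminal alkyne: kinetic deprotonation at the methyl group, O-phosphorylation of the enolate and base-induced elimination of diethyl phosphate. The tetrasubstituted ring alkene is inert to these conditions.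

Step 2
Reactants: 3 2-(but-3-yn-1-yl)-1,3,3-trimethylcyclohex-1-ene; 4 oxirane
Product: 7 (3E)-4-methyl-6-(2,6,6-trimethylcyclohex-1-en-1-yl)hex-3-en-1-ol, via alkenylalane 5 (not isolated), via lithium alkenylaluminate 6 (not isolated)
Conditions: Me3Al (2.5 equiv), Cp2ZrCl2 (0.25 equiv), CH2Cl2, 0 °C → rt; evaporate volatiles, hexane; n-BuLi, 0 °C; oxirane, THF, 0 °C → rt; aq. HCl
Reagents that add atoms: trimethylaluminium, C[Al](C)C
Why: Zirconium-catalysed methylalumination (Negishi carboalumination) adds methyl and aluminium syn across the terminal alkyne with aluminium on the terminal carbon, which fixes the E geometry. Conversion into the more nucleophilic aluminate lets the alkenyl group open oxirane with retention of the alkene geometry.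

Step 3
Reactants: 7 (3E)-4-methyl-6-(2,6,6-trimethylcyclohex-1-en-1-yl)hex-3-en-1-ol
Product: 8 2-[(3E)-6-iodo-3-methylhex-3-en-1-yl]-1,3,3-trimethylcyclohex-1-ene
Conditions: I2, PPh3, imidazole, CH2Cl2, 0 °C → rt
Reagents that add atoms: iodine, II
Why: Appel-type iodination of a primary alcohol by SN2 displacement of the alkoxyphosphonium ion. The neutral conditions leave both alkenes and their geometry untouched.

Step 4
Reactants: 8 2-[(3E)-6-iodo-3-methylhex-3-en-1-yl]-1,3,3-trimethylcyclohex-1-ene; 9 ethyl 2-[bis(2-methylphenoxy)phosphoryl]acetate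
Product: 10 ethyl (5E)-2-[bis(2-methylphenoxy)phosphoryl]-6-methyl-8-(2,6,6-trimethylcyclohex-1-en-1-yl)oct-5-enoate (racemic at C2)
Conditions: 9 (1.5 equiv), NaH, DMSO–THF, rt; then 8, rt → 45 °C
Reagents that add atoms: none
Why: SN2 C-alkylation of the sodium salt of a diaryl phosphonoacetate with a primary iodide, the usual entry to α-substituted reagents of this class. The weakly basic anion should not eliminate the homoallylic iodide, and excess 9 suppresses dialkylation.

Step 5
Reactants: 11 tert-butyl 3-oxobutanoate; 12 benzyl chloromethyl ether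
Product: 13 tert-butyl 5-(benzyloxy)-3-oxopentanoate
Conditions: NaH, THF, 0 °C; n-BuLi, 0 °C; then 12, −78 °C → 0 °C; aq. HCl
Reagents that add atoms: none
Why: Weiler dianion alkylation: the acetoacetate dianion reacts at its more basic γ-carbon with the reactive chloromethyl ether and gives the 5-benzyloxy β-keto ester in one step.

Step 6
Reactants: 13 tert-butyl 5-(benzyloxy)-3-oxopentanoate; 14 methyl bromoacetate
Product: 15 1-tert-butyl 4-methyl 2-[3-(benzyloxy)propanoyl]butanedioate (racemic)
Conditions: NaH (1.0 equiv), THF, 0 °C; then 14, 0 °C → rt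
Reagents that add atoms: none
Why: SN2 mono-C-alkylation of a β-keto ester enolate with an α-bromo ester. The new centre C3′ forms racemic and stays configurationally labile between ketone and ester, which is what step 7 requires.

Step 7
Reactants: 15 1-tert-butyl 4-methyl 2-[3-(benzyloxy)propanoyl]butanedioate
Product: 18 tert-butyl (2R,3S)-2-[2-(benzyloxy)ethyl]-5-oxooxolane-3-carboxylate (trans paraconate), via hydroxy diester 16 (not isolated), via lactone epimer mixture 17 (not isolated)
Conditions: H2 (50 bar), RuCl2[(R)-BINAP] (1 mol %), MeOH, 50 °C; evaporate; DBU (0.2 equiv), toluene, rt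
Reagents that add atoms: none
Why: The ketone and the tert-butyl ester carbonyl of 15 chelate the ruthenium hydride (divalent ruthenium) and hydride is delivered to the face of C6 left open by the (R)-BINAP quadrants, while the C3′ epimers of 15 interconvert through the enol faster than either is reduced. The closest known reaction type is the RuCl2(BINAP) hydrogenation of 2-substituted 3-oxo esters with dynamic kinetic resolution, which includes 2-acylsuccinates that lactonise to paraconates. C6 is thus set by the ligand (6R expected for the R ligand). The C6 hydroxyl of 16 then displaces methoxide from the methyl ester in a 5-exo-trig acyl substitution; attack on the tert-butyl ester would give a β-lactone and does not compete. C3′ is not left to the kinetic diastereoselectivity of the hydrogenation, which is unreliable for acyclic 2-alkyl substrates, but is set thermodynamically on the five-membered ring, where DBU equilibrates the ester α-centre of 17 to the trans arrangement of the C5 arm and the carboxylate. Ring opening by β-elimination of the C6 oxygen from the C3′ enolate is the reverse of a 5-endo-trig closure and is stereoelectronically disfavoured, so the epimerisation should be clean. The selectivities needed are ketone over esters and benzyl ether, secured by the chelating β-keto ester and the inertness of this catalyst to O-benzyl, and a face selectivity independent of C3′, secured by fast enolisation between two carbonyls.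

Step 8
Reactants: 18 tert-butyl (2R,3S)-2-[2-(benzyloxy)ethyl]-5-oxooxolane-3-carboxylate
Product: 19 (2R,3S)-2-[2-(benzyloxy)ethyl]-5-oxooxolane-3-carboxylic acid
Conditions: TFA–CH2Cl2 (1:4), 0 °C → rt
Reagents that add atoms: none
Why: Acidolysis of the tert-butyl ester with loss of isobutene. The benzyl ether, the γ-lactone and both stereocentres are stable under these non-epimerising conditions.

Step 9
Reactants: 19 (2R,3S)-2-[2-(benzyloxy)ethyl]-5-oxooxolane-3-carboxylic acid
Product: 20 (4R,5R)-5-[2-(benzyloxy)ethyl]-4-(hydroxymethyl)oxolan-2-one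
Conditions: BH3·SMe2 (1.3 equiv), THF, 0 °C → rt; MeOH
Reagents that add atoms: none
Why: Chemoselective borane reduction of a carboxylic acid through its acyloxyborane, which is much faster than reduction of the γ-lactone. No base is present, so the freed C4′ hydroxyl should not move the lactone.

Step 10
Reactants: 20 (4R,5R)-5-[2-(benzyloxy)ethyl]-4-(hydroxymethyl)oxolan-2-one
Product: 21 (4R,5R)-5-[2-(benzyloxy)ethyl]-4-({[tert-butyl(dimethyl)silyl]oxy}methyl)oxolan-2-one
Conditions: TBSCl, imidazole, CH2Cl2, 0 °C → rt
Reagents that add atoms: tert-butyl(chloro)dimethylsilane, CC(C)(C)[Si](C)(C)Cl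
Why: Standard silylation of a primary alcohol, carried out promptly so that the hydroxymethyl lactone is not left under conditions that could equilibrate the two possible γ-lactones.

Step 11
Reactants: 21 (4R,5R)-5-[2-(benzyloxy)ethyl]-4-({[tert-butyl(dimethyl)silyl]oxy}methyl)oxolan-2-one
Product: 22 (4R,5R)-4-({[tert-butyl(dimethyl)silyl]oxy}methyl)-5-(2-hydroxyethyl)oxolan-2-one
Conditions: H2 (1 bar), Pd/C (10 wt %), EtOAc, rt
Reagents that add atoms: none
Why: Hydrogenolysis of the benzyl ether on palladium, placed here because no alkene is yet present. The silyl ether and the lactone are stable in a neutral aprotic solvent.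

Step 12
Reactants: 22 (4R,5R)-4-({[tert-butyl(dimethyl)silyl]oxy}methyl)-5-(2-hydroxyethyl)oxolan-2-one
Product: 23 2-[(2R,3R)-3-({[tert-butyl(dimethyl)silyl]oxy}methyl)-5-oxooxolan-2-yl]acetaldehyde
Conditions: Dess–Martin periodinane, CH2Cl2, 0 °C → rt; used crude at once
Reagents that add atoms: none
Why: Dess–Martin oxidation of the primary alcohol under base-free conditions, chosen because the β-acyloxy aldehyde would eliminate with amine bases.

Step 13
Reactants: 23 2-[(2R,3R)-3-({[tert-butyl(dimethyl)silyl]oxy}methyl)-5-oxooxolan-2-yl]acetaldehyde; 10 ethyl (5E)-2-[bis(2-methylphenoxy)phosphoryl]-6-methyl-8-(2,6,6-trimethylcyclohex-1-en-1-yl)oct-5-enoate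
Product: 24 ethyl (2Z,5E)-2-{2-[(2R,3R)-3-({[tert-butyl(dimethyl)silyl]oxy}methyl)-5-oxooxolan-2-yl]ethylidene}-6-methyl-8-(2,6,6-trimethylcyclohex-1-en-1-yl)oct-5-enoate
Conditions: 10 (1.2 equiv), NaH (1.1 equiv), THF, 0 °C; then 23, −78 °C → 0 °C
Reagents that add atoms: none
Why: Z-selective Horner–Wadsworth–Emmons olefination with a diaryl phosphonate (Ando variant): the electron-poor aryloxy groups make collapse of the kinetically formed adduct fast and irreversible, which places the ester cis to the aldehyde-derived CH2. The preformed, weakly basic phosphonate anion at low temperature should spare the β-acyloxy aldehyde.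

Step 14
Reactants: 24 ethyl (2Z,5E)-2-{2-[(2R,3R)-3-({[tert-butyl(dimethyl)silyl]oxy}methyl)-5-oxooxolan-2-yl]ethylidene}-6-methyl-8-(2,6,6-trimethylcyclohex-1-en-1-yl)oct-5-enoate
Product: 27 (6R)-3-[(3E)-4-methyl-6-(2,6,6-trimethylcyclohex-1-en-1-yl)hex-3-en-1-yl]-6-[(3R)-5-oxooxolan-3-yl]-5,6-dihydro-2H-pyran-2-one (CNP0207009.2), via primary alcohol 25 (not isolated), via transposed hydroxy enoate 26 (not isolated)
Conditions: CSA (0.2 equiv), MeOH, 0 °C → rt; evaporate; CSA (0.1 equiv), toluene, 50 °C
Reagents that add atoms: none
Why: Acidic methanolysis removes the primary silyl ether; the C4′ hydroxyl of 25 then adds to C1′ and the tetrahedral intermediate releases the C6 hydroxyl (acid-catalysed translactonisation, 5-exo-trig), which is trapped by 6-exo-trig lactonisation onto the Z-enoate with loss of ethanol. Ring A plus ring B is the only arrangement in which both carboxyls sit in five- or six-membered lactones, so the equilibria should drain to 27; no stereocentre is touched.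

## Compound list

1 | dihydro-β-ionone, 4-(2,6,6-trimethylcyclohex-1-en-1-yl)butan-2-one | CC1=C(CCC(C)=O)C(C)(C)CCC1 | starting material
2 | diethyl 4-(2,6,6-trimethylcyclohex-1-en-1-yl)but-1-en-2-yl phosphate | CCOP(=O)(OCC)OC(=C)CCC1=C(C)CCCC1(C)C | intermediate (not isolated)
3 | 2-(but-3-yn-1-yl)-1,3,3-trimethylcyclohex-1-ene | C#CCCC1=C(C)CCCC1(C)C | intermediate
4 | oxirane | C1CO1 | starting material
5 | dimethyl[(1E)-2-methyl-4-(2,6,6-trimethylcyclohex-1-en-1-yl)but-1-en-1-yl]alumane | C[Al](C)/C=C(\C)CCC1=C(C)CCCC1(C)C | intermediate (not isolated)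
6 | lithium butyl(dimethyl)[(1E)-2-methyl-4-(2,6,6-trimethylcyclohex-1-en-1-yl)but-1-en-1-yl]aluminate | [Li+].CCCC[Al-](C)(C)/C=C(\C)CCC1=C(C)CCCC1(C)C | intermediate (not isolated)
7 | (3E)-4-methyl-6-(2,6,6-trimethylcyclohex-1-en-1-yl)hex-3-en-1-ol | OCC/C=C(\C)CCC1=C(C)CCCC1(C)C | intermediate
8 | 2-[(3E)-6-iodo-3-methylhex-3-en-1-yl]-1,3,3-trimethylcyclohex-1-ene | ICC/C=C(\C)CCC1=C(C)CCCC1(C)C | intermediate
9 | ethyl 2-[bis(2-methylphenoxy)phosphoryl]acetate | CCOC(=O)CP(=O)(Oc1ccccc1C)Oc1ccccc1C | starting material
10 | ethyl (5E)-2-[bis(2-methylphenoxy)phosphoryl]-6-methyl-8-(2,6,6-trimethylcyclohex-1-en-1-yl)oct-5-enoate (racemic at C2) | CCOC(=O)C(CC/C=C(\C)CCC1=C(C)CCCC1(C)C)P(=O)(Oc1ccccc1C)Oc1ccccc1C | intermediate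
11 | tert-butyl 3-oxobutanoate | CC(=O)CC(=O)OC(C)(C)C | starting material
12 | benzyl chloromethyl ether | ClCOCc1ccccc1 | starting material
13 | tert-butyl 5-(benzyloxy)-3-oxopentanoate | CC(C)(C)OC(=O)CC(=O)CCOCc1ccccc1 | intermediate
14 | methyl bromoacetate | COC(=O)CBr | starting material
15 | 1-tert-butyl 4-methyl 2-[3-(benzyloxy)propanoyl]butanedioate (racemic) | CC(C)(C)OC(=O)C(CC(=O)OC)C(=O)CCOCc1ccccc1 | intermediate
16 | 1-tert-butyl 4-methyl 2-[(1R)-3-(benzyloxy)-1-hydroxypropyl]butanedioate (C2 epimers) | CC(C)(C)OC(=O)C(CC(=O)OC)[C@H](O)CCOCc1ccccc1 | intermediate (not isolated)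
17 | tert-butyl (2R)-2-[2-(benzyloxy)ethyl]-5-oxooxolane-3-carboxylate (C3 epimers) | CC(C)(C)OC(=O)C1CC(=O)O[C@@H]1CCOCc1ccccc1 | intermediate (not isolated)
18 | tert-butyl (2R,3S)-2-[2-(benzyloxy)ethyl]-5-oxooxolane-3-carboxylate (trans) | CC(C)(C)OC(=O)[C@H]1CC(=O)O[C@@H]1CCOCc1ccccc1 | intermediate
19 | (2R,3S)-2-[2-(benzyloxy)ethyl]-5-oxooxolane-3-carboxylic acid | OC(=O)[C@H]1CC(=O)O[C@@H]1CCOCc1ccccc1 | intermediate
20 | (4R,5R)-5-[2-(benzyloxy)ethyl]-4-(hydroxymethyl)oxolan-2-one | OC[C@H]1CC(=O)O[C@@H]1CCOCc1ccccc1 | intermediate
21 | (4R,5R)-5-[2-(benzyloxy)ethyl]-4-({[tert-butyl(dimethyl)silyl]oxy}methyl)oxolan-2-one | CC(C)(C)[Si](C)(C)OC[C@H]1CC(=O)O[C@@H]1CCOCc1ccccc1 | intermediate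
22 | (4R,5R)-4-({[tert-butyl(dimethyl)silyl]oxy}methyl)-5-(2-hydroxyethyl)oxolan-2-one | CC(C)(C)[Si](C)(C)OC[C@H]1CC(=O)O[C@@H]1CCO | intermediate
23 | 2-[(2R,3R)-3-({[tert-butyl(dimethyl)silyl]oxy}methyl)-5-oxooxolan-2-yl]acetaldehyde | CC(C)(C)[Si](C)(C)OC[C@H]1CC(=O)O[C@@H]1CC=O | intermediate
24 | ethyl (2Z,5E)-2-{2-[(2R,3R)-3-({[tert-butyl(dimethyl)silyl]oxy}methyl)-5-oxooxolan-2-yl]ethylidene}-6-methyl-8-(2,6,6-trimethylcyclohex-1-en-1-yl)oct-5-enoate | CCOC(=O)/C(CC/C=C(\C)CCC1=C(C)CCCC1(C)C)=C\C[C@H]2OC(=O)C[C@@H]2CO[Si](C)(C)C(C)(C)C | intermediate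
25 | ethyl (2Z,5E)-2-{2-[(2R,3R)-3-(hydroxymethyl)-5-oxooxolan-2-yl]ethylidene}-6-methyl-8-(2,6,6-trimethylcyclohex-1-en-1-yl)oct-5-enoate | CCOC(=O)/C(CC/C=C(\C)CCC1=C(C)CCCC1(C)C)=C\C[C@H]2OC(=O)C[C@@H]2CO | intermediate (not isolated)
26 | ethyl (2Z,5E)-2-{(3R)-3-hydroxy-3-[(3R)-5-oxooxolan-3-yl]propylidene}-6-methyl-8-(2,6,6-trimethylcyclohex-1-en-1-yl)oct-5-enoate | CCOC(=O)/C(CC/C=C(\C)CCC1=C(C)CCCC1(C)C)=C\C[C@@H](O)[C@H]2COC(=O)C2 | intermediate (not isolated)
27 | (6R)-3-[(3E)-4-methyl-6-(2,6,6-trimethylcyclohex-1-en-1-yl)hex-3-en-1-yl]-6-[(3R)-5-oxooxolan-3-yl]-5,6-dihydro-2H-pyran-2-one | CC1=C(CC/C(C)=C/CCC2=CC[C@H]([C@H]3COC(=O)C3)OC2=O)C(C)(C)CCC1 | target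

## Step count and risks

Total step count: 14. Longest linear sequence: 10 steps (steps 5–14, from 11 to 27). The chain fragment takes 4 steps (1–4) and joins at step 13.

**Step 7 (key step).** The hindered 2-substituted tert-butyl 3-oxo ester may hydrogenate slowly, and coordination of the methyl ester arm or the benzyl ether to ruthenium may erode the face selectivity at C6. Convergence at C3′ may also stay incomplete if the base equilibration is sluggish.
Fallback, from 13 back to 18: 13 itself, an unsubstituted 3-oxo ester and the best-behaved substrate class for the same catalyst, is hydrogenated to tert-butyl (3R)-5-(benzyloxy)-3-hydroxypentanoate F1. Fráter–Seebach alkylation of the dianion of F1 (LiN(i-Pr)2, 2.2 equiv, THF) with 14 gives the anti hydroxy diester F2. F2 lactonises on mildly acidic work-up to the cis lactone F3, and the DBU treatment of step 7 converts F3 into 18. C6 then comes from a reduction without any α-substituent and C3′ from substrate control plus equilibration.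

**Step 14.** The translactonisation may be slower than acid-promoted damage to the 1,5-diene (cation–olefin cyclisation, double-bond migration) or than conjugate addition of the C4′ hydroxyl to the enoate. The equilibrium between the two γ-lactones is expected to lie on the side of 25, so the step depends entirely on trapping by ring A.
Fallback, from 21 back to 26: the lactone of 21 is opened with Me2AlN(OMe)Me (from AlMe3 and MeNHOMe·HCl) to the hydroxy Weinreb amide F4. Its C6 hydroxyl is silylated (TBSOTf, 2,6-lutidine) to F5. The primary silyl ether alone is removed (CSA, MeOH, 0 °C), whereupon the γ-hydroxy amide closes ring B to give F6. Hydrogenolysis gives alcohol F7, and Dess–Martin oxidation gives the β-silyloxy aldehyde F8, which no longer carries an acyloxy leaving group. Olefination with 10 as in step 13 gives F9, and HF·pyridine removes the secondary silyl ether to give 26, which lactonises to 27. Each hydroxyl then has a single acyl partner and no lactone has to migrate.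

**Step 13.** The aldehyde may lose the lactone carboxylate by β-elimination under the basic conditions, and the α-branched reagent may give insufficient Z-selectivity; the E isomer cannot lactonise.
Fallback, from 23 back to 27: Still–Gennari olefination of 23 with commercial methyl bis(2,2,2-trifluoroethyl)phosphonoacetate (KN(SiMe3)2, 18-crown-6, THF, −78 °C) gives the disubstituted Z-enoate F10. The acid treatment of step 14 carries F10 through the alcohol F11 and the transposed hydroxy ester F12 to the chain-free bis-lactone F13 (identical with A4). α-Iodination (I2, pyridine) gives F14. Negishi coupling of F14 with the alkylzinc iodide F15 (from 8, Zn, LiCl, THF) under PdCl2(dppf) gives 27. The chain is then attached by sp2–sp3 coupling after ring A exists.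

**Step 2.** Opening of oxirane by the aluminate may be sluggish, with competing transfer of butyl or methyl, and the methylalumination may not be fully regioselective.
Fallback, from 3 back to 7: the alkenylalane 5 is made as before and cleaved with I2 to the (E)-alkenyl iodide F16, which can be purified. Iodine–lithium exchange (t-BuLi, 2 equiv, Et2O, −78 °C) gives the alkenyllithium F17, which opens oxirane in the presence of BF3·OEt2 to give 7.

## Further compounds

F1 | step 7 | tert-butyl (3R)-5-(benzyloxy)-3-hydroxypentanoate | CC(C)(C)OC(=O)C[C@H](O)CCOCc1ccccc1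
F2 | step 7 | 1-tert-butyl 4-methyl (2R)-2-[(1R)-3-(benzyloxy)-1-hydroxypropyl]butanedioate | CC(C)(C)OC(=O)[C@H](CC(=O)OC)[C@H](O)CCOCc1ccccc1
F3 | step 7 | tert-butyl (2R,3R)-2-[2-(benzyloxy)ethyl]-5-oxooxolane-3-carboxylate (cis) | CC(C)(C)OC(=O)[C@@H]1CC(=O)O[C@@H]1CCOCc1ccccc1
F4 | step 14 | (3R,4R)-6-(benzyloxy)-3-({[tert-butyl(dimethyl)silyl]oxy}methyl)-4-hydroxy-N-methoxy-N-methylhexanamide | CON(C)C(=O)C[C@H](CO[Si](C)(C)C(C)(C)C)[C@H](O)CCOCc1ccccc1
F5 | step 14 | (3R,4R)-6-(benzyloxy)-4-{[tert-butyl(dimethyl)silyl]oxy}-3-({[tert-butyl(dimethyl)silyl]oxy}methyl)-N-methoxy-N-methylhexanamide | CON(C)C(=O)C[C@H](CO[Si](C)(C)C(C)(C)C)[C@H](O[Si](C)(C)C(C)(C)C)CCOCc1ccccc1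
F6 | step 14 | (4R)-4-[(1R)-3-(benzyloxy)-1-{[tert-butyl(dimethyl)silyl]oxy}propyl]oxolan-2-one | CC(C)(C)[Si](C)(C)O[C@H](CCOCc1ccccc1)[C@H]1COC(=O)C1
F7 | step 14 | (4R)-4-[(1R)-1-{[tert-butyl(dimethyl)silyl]oxy}-3-hydroxypropyl]oxolan-2-one | CC(C)(C)[Si](C)(C)O[C@H](CCO)[C@H]1COC(=O)C1
F8 | step 14 | (3R)-3-{[tert-butyl(dimethyl)silyl]oxy}-3-[(3R)-5-oxooxolan-3-yl]propanal | CC(C)(C)[Si](C)(C)O[C@H](CC=O)[C@H]1COC(=O)C1
F9 | step 14 | ethyl (2Z,5E)-2-{(3R)-3-{[tert-butyl(dimethyl)silyl]oxy}-3-[(3R)-5-oxooxolan-3-yl]propylidene}-6-methyl-8-(2,6,6-trimethylcyclohex-1-en-1-yl)oct-5-enoate | CCOC(=O)/C(CC/C=C(\C)CCC1=C(C)CCCC1(C)C)=C\C[C@@H](O[Si](C)(C)C(C)(C)C)[C@H]2COC(=O)C2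
F10 | step 13 | methyl (2Z)-4-[(2R,3R)-3-({[tert-butyl(dimethyl)silyl]oxy}methyl)-5-oxooxolan-2-yl]but-2-enoate | COC(=O)/C=C\C[C@H]1OC(=O)C[C@@H]1CO[Si](C)(C)C(C)(C)C
F11 | step 13 | methyl (2Z)-4-[(2R,3R)-3-(hydroxymethyl)-5-oxooxolan-2-yl]but-2-enoate | COC(=O)/C=C\C[C@H]1OC(=O)C[C@@H]1CO
F12 | step 13 | methyl (2Z,5R)-5-hydroxy-5-[(3R)-5-oxooxolan-3-yl]pent-2-enoate | COC(=O)/C=C\C[C@@H](O)[C@H]1COC(=O)C1
F13 | step 13 | (6R)-6-[(3R)-5-oxooxolan-3-yl]-5,6-dihydro-2H-pyran-2-one | O=C1C=CC[C@H]([C@H]2COC(=O)C2)O1
F14 | step 13 | (6R)-3-iodo-6-[(3R)-5-oxooxolan-3-yl]-5,6-dihydro-2H-pyran-2-one | O=C1C(I)=CC[C@H]([C@H]2COC(=O)C2)O1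
F15 | step 13 | iodo[(3E)-4-methyl-6-(2,6,6-trimethylcyclohex-1-en-1-yl)hex-3-en-1-yl]zinc | I[Zn]CC/C=C(\C)CCC1=C(C)CCCC1(C)C
F16 | step 2 | 2-[(3E)-4-iodo-3-methylbut-3-en-1-yl]-1,3,3-trimethylcyclohex-1-ene | I/C=C(\C)CCC1=C(C)CCCC1(C)C
F17 | step 2 | [(1E)-2-methyl-4-(2,6,6-trimethylcyclohex-1-en-1-yl)but-1-en-1-yl]lithium | [Li]/C=C(\C)CCC1=C(C)CCCC1(C)C
A1 | alternative 1 | (2S,6R)-2-methoxy-3-[(3E)-4-methyl-6-(2,6,6-trimethylcyclohex-1-en-1-yl)hex-3-en-1-yl]-6-[(3R)-5-oxooxolan-3-yl]-3,6-dihydro-2H-pyran (cis) | CC1=C(CC/C(C)=C/CCC2=CC[C@H]([C@H]3COC(=O)C3)O[C@@H]2OC)C(C)(C)CCC1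
A2 | alternative 1 | (1E)-1-methoxy-2-[(3E)-4-methyl-6-(2,6,6-trimethylcyclohex-1-en-1-yl)hex-3-en-1-yl]buta-1,3-diene | CO/C=C(/C=C)CC/C=C(\C)CCC1=C(C)CCCC1(C)C
A3 | alternative 1 | (3R)-5-oxooxolane-3-carbaldehyde | O=C[C@H]1COC(=O)C1
A4 | alternative 2 | (6R)-6-[(3R)-5-oxooxolan-3-yl]-5,6-dihydro-2H-pyran-2-one | O=C1C=CC[C@H]([C@H]2COC(=O)C2)O1
A5 | alternative 2 | 2-[(2R)-6-oxo-3,6-dihydro-2H-pyran-2-yl]ethyl diazoacetate | [N-]=[N+]=CC(=O)OCC[C@H]1CC=CC(=O)O1
A6 | alternative 3 | (6R)-6-[(3R)-5-hydroxyoxolan-3-yl]-3-[(3E)-4-methyl-6-(2,6,6-trimethylcyclohex-1-en-1-yl)hex-3-en-1-yl]-5,6-dihydro-2H-pyran-2-one (anomeric mixture) | CC1=C(CC/C(C)=C/CCC2=CC[C@H]([C@H]3COC(O)C3)OC2=O)C(C)(C)CCC1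
A7 | alternative 3 | (6R)-6-(3-hydroxyprop-1-en-2-yl)-3-[(3E)-4-methyl-6-(2,6,6-trimethylcyclohex-1-en-1-yl)hex-3-en-1-yl]-5,6-dihydro-2H-pyran-2-one | CC1=C(CC/C(C)=C/CCC2=CC[C@H](C(=C)CO)OC2=O)C(C)(C)CCC1
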